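## The problem

Kazinol B is a (2S)-flavan: a 7-hydroxychroman (rings A and C) that carries at C2 a benzene ring B with five substituents. Going round ring B, C1' holds the flavan carbon, C2' a prenyl group, C3' a free hydroxyl, C4' and C5' are the oxygen- and carbon-bearing atoms of a fused 2,2-dimethyl-2H-pyran, and only C6' keeps a hydrogen. The hard part is this ring: prenyl and pyran must sit next to the two oxygens of a catechol in one fixed orientation relative to C1', and substitution or Claisen chemistry on a catechol has little to tell O3' from O4'. The only stereocentre is C2, a benzylic ether carbon with no neighbouring stereo element, so it has to be set by a reagent or catalyst. Once set it is fragile, because the para C4' oxygen stabilises a benzylic cation and acid can open or racemise ring C. Acid also closes an ortho-prenylphenol to a chroman and attacks the chromene double bond, oxidants attack both alkenes, and catalytic hydrogenation is excluded, so the end game has to be basic or neutral. A short route is possible because C2', C3', C4' and C5' carry carbon, oxygen, oxygen and carbon, which is the pattern of C6, C5, C4 and C3 of a 4,5-dioxygenated 2-pyranone whose C3/C4-oxygen edge already bears the dimethylpyran. The two missing atoms, C1' and C6', carry a carbonyl-level carbon and a hydrogen, the substituents of a terminal ynone, and the ketone delivered at C1' is the handle for setting C2.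

## Retrosynthesis

**Target 19 to bis-methyl ether 18.** The two O–CH3 bonds are cut last. Both phenols travel as methyl ethers because the methyl groups come free of charge with the commercial building blocks 2 and 9. One thiolate operation then unmasks both under basic, non-oxidising conditions, so no acid meets the finished prenylphenol, chromene or C2 centre. The forward step must perform two SN2 demethylations without touching the alkenes or the benzylic ether.

**Flavan 18 to bromo alcohol 17.** Ring C is opened at O1–C8a. The neighbouring cut, C2–O1, would create the stereocentre by substitution at an electron-rich benzylic carbon, where ionisation erodes configuration. Cutting the aryl–oxygen bond leaves the carbinol C–O bond untouched, so configuration is simply carried over. The precursor is an open-chain secondary alcohol with an ortho-bromoaryl group three atoms away. The forward step is a copper-catalysed intramolecular aryl etherification forming a six-membered ring.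

**Alcohol 17 to ketone 16.** The C2–H bond is cut, reducing the only stereocentre to a prochiral aryl alkyl ketone. The forward reduction must be catalyst-controlled and must spare the aryl bromide, the prenyl group and the chromene. That points to polar transfer hydrogenation, not H2 over a metal surface.

**Ketone 16 to pyranopyranone 8 and ynone 14 (the strategic cut).** Ring B is taken apart at C1'–C2' and C5'–C6', with the lactone bridge O6–C5(=O) of 8 restored in the retrosynthetic direction. The obvious neighbour, acylation of a preformed 8-methoxy-7-prenylchromene, needs Lewis acid that the prenyl and chromene groups will not tolerate, must choose between the two free positions C5 and C6, and still leaves that arene to be made from a catechol. The cycloaddition makes the benzene and installs the ketone together, and the relative positions of prenyl, methoxy, pyran oxygen and pyran carbon are already fixed in 8. Both precursors are achiral and three steps from commercial material. The forward reaction must be regioselective (acyl next to prenyl) and must use the pyranone diene in preference to the 2H-pyran diene.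

**Pyranopyranone 8 to hydroxypyranone 5 and enal 6.** The 2H-pyran is cut at C4–C4a and O1–C2, a formal [3+3] disconnection. It is preferred over O-alkylation/Claisen routes because the hydroxypyranone has only one nucleophilic carbon (C3) and one adjacent oxygen, so there is no regiochemical choice. The forward step is a Knoevenagel condensation followed by oxa-6π closure.

**Hydroxypyranone 5 to triketo ester 4, then to acid 1 and keto ester 2 (via acyl imidazole 3).** The lactone C–O bond is cut, then the bond between C4 of 2 and the acyl carbon of 1. This assigns the ring B substituents to simple pieces: the methoxy group of 2 becomes the C3' oxygen and the acyl chain of 1 becomes the prenyl group. The forward steps are a dianion γ-acylation and a base-mediated lactonisation. The β,γ-double bond of 1 must not move.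

**Ynone 14 to Weinreb amide 12 and ethynylmagnesium bromide 13; 12 to enamide 11; 11 to aldehyde 9 and phosphonate 10.** The acyl–alkyne bond is cut first, then the C=C bond of the cinnamoyl precursor. The bromine of 9 is the future C8a leaving group and its methoxy group the future C7 hydroxyl. The only demand is to reduce the conjugated alkene without hydrogenolysis of the C–Br bond.

## Roads not taken

**Alternative 1:** The cut goes through O1–C2 and C3–C4 of ring C. The ortho-quinone methide from 2-hydroxy-4-(pivaloyloxy)benzyl alcohol A2 would be generated under a chiral BINOL-derived phosphoric acid and trapped by 8-(tert-butyldimethylsilyloxy)-2,2-dimethyl-6-vinyl-2H-chromene A3 to give (2S)-2-[8-(tert-butyldimethylsilyloxy)-2,2-dimethyl-2H-chromen-6-yl]chroman-7-yl pivalate A1.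
- Merits: it is the most convergent plan. Ring C and the stereocentre arise in one catalytic step, with no aryl halide and no ketone reduction.
- Weak points:
  - The methide from A2 has no substituent on its exocyclic carbon and carries an acyloxy group. It is less stabilised than the aryl-substituted methides on which this asymmetric chemistry is normally run, and facial selection rests on the approach of the styrene alone.
  - A3 holds two styrene-type alkenes. The chromene C3=C4 bond can compete as the 2π partner and is itself acid-sensitive.
  - A1 has no prenyl group. It would have to be introduced late at C2', the most hindered position of ring B, by C-alkylation of a phenoxide in competition with O-alkylation, on a molecule that already contains the labile C2 centre.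
- Comparison: in convergence and in how the stereocentre is made this road is better than the chosen plan, which spends two steps (reduction, etherification) on what A1 achieves in one. The chosen plan sets against it that all five ring B substituents, prenyl included, are in place before the stereocentre exists.

**Alternative 2:** The cut is again O1–C8a, but ring A is carried as a cyclohexane-1,3-dione. The hydroxy dione 4-{(3S)-3-[8-(tert-butyldimethylsilyloxy)-2,2-dimethyl-7-(3-methylbut-2-en-1-yl)-2H-chromen-6-yl]-3-hydroxypropyl}cyclohexane-1,3-dione A5 condenses to the bicyclic vinylogous ester (2S)-2-aryl-2,3,4,4a,5,6-hexahydro-7H-chromen-7-one A4, which is then dehydrogenated to the phenol.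
- Merits: the ring closure is a simple condensation with guaranteed retention, needs no copper and no aryl bromide, and both C4a epimers of A4 converge.
- Weak points:
  - Aromatising A4 needs an oxidant, a halogenation–elimination or a hot metal-mediated dehydrogenation, in a molecule with a prenyl group, a chromene and a benzylic ether C–H, which are the groups such reagents attack.
  - The condensation is normally acid-driven, which threatens C2.
  - The alkylated dione A5 must itself be assembled.
  - The alternative says nothing about ring B, whose aryl ketone still has to be made.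
- Comparison: stereocontrol is equal (the same ketone reduction) and the bond-forming event is gentler. The chosen plan keeps ring A aromatic from the start at the price of one copper-catalysed step, and it also solves the ring B problem.

**Alternative 3:** The cut removes C2'–CH2, C5'–CH= and the pyran ring in one thermal operation. The bis-ether (2S)-2-[3-(2-methylbut-3-en-2-yloxy)-4-(2-methylbut-3-yn-2-yloxy)phenyl]chroman-7-yl pivalate A7 would undergo two aromatic Claisen rearrangements and an oxa-6π closure to give kazinol B 7-O-pivalate A6.
- Merits: each ether has one free ortho position (C2' for O3', C5' for O4'), so both C–C bonds are regiochemically enforced. The cascade needs no reagent and the flavan can be made early on simple material.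
- Weak points:
  - The difficulty moves to A7. The two catechol oxygens must be told apart and turned into two different hindered tertiary ethers, so the order and selectivity of etherification are critical.
  - Tertiary allyl aryl ethers ionise or fragment on heating in competition with the [3,3] shift.
  - The first rearrangement must deliver carbon to the crowded C2' position.
  - The full thermal load falls on the finished C2 centre.
- Comparison: once the flavan is in hand this road is as short as the chosen one or shorter, and its regiocontrol is equally structural. The chosen plan sets against it that no catechol is ever differentiated: the pyran oxygen comes from the C4 hydroxyl of pyranone 5 and the free phenol from the methoxy group of 2, so they are distinct from step 1.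

Key step: step 7

## Route

Assumption: 2-bromo-4-methoxybenzaldehyde (9), phosphonate 10 and HC≡CMgBr solution (13) are taken as commercial, so the ring A phenol is carried as its methyl ether from the start. Compounds 4 and 15 are racemic and are written without configuration.

Step 1
Reactants: 1 4-methylpent-3-enoic acid; 2 methyl 4-methoxy-3-oxobutanoate (methyl 4-methoxyacetoacetate)
Product: 4 methyl 4-methoxy-8-methyl-3,5-dioxonon-7-enoate (racemic at C4; enolised), via 1-(imidazol-1-yl)-4-methylpent-3-en-1-one 3 (not isolated)
Conditions: 1, CDI, THF, rt (gives 3); separately 2 (2.2 equiv), NaH then n-BuLi, THF, 0 °C; add 3 at −78 °C, warm to 0 °C; aq NH4Cl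
Reagents that add atoms: 1,1'-carbonyldiimidazole (CDI), O=C(n1ccnc1)n1ccnc1 (supplies the imidazole of 3; none of its atoms remain in 4)
Why: CDI turns acid 1 into acyl imidazole 3; the γ-carbon (C4) of the sodium–lithium dianion of 2 is its most nucleophilic site and is C-acylated in a Claisen-type dianion acylation, the excess dianion absorbing the proton of the more acidic triketone product. Addition at −78 °C is meant to outrun proton transfer from the β,γ-unsaturated acyl donor.

Step 2
Reactants: 4 methyl 4-methoxy-8-methyl-3,5-dioxonon-7-enoate
Product: 5 4-hydroxy-5-methoxy-6-(3-methylbut-2-en-1-yl)-2H-pyran-2-one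
Conditions: DBU (1.2 equiv), toluene, 80 °C; then cold 1 M HCl
Reagents that add atoms: none
Why: Base-mediated lactonisation of a 3,5-diketo ester: the C5 enol oxygen attacks the ester (6-exo-trig) and methanol is lost to give the 4-hydroxy-2-pyranone. As its DBU salt the product is an anion, which shields the prenyl CH2 from deprotonation and keeps the double bond out of conjugation.

Step 3
Reactants: 5 4-hydroxy-5-methoxy-6-(3-methylbut-2-en-1-yl)-2H-pyran-2-one; 6 3-methylbut-2-enal
Product: 8 8-methoxy-2,2-dimethyl-7-(3-methylbut-2-en-1-yl)-2H,5H-pyrano[4,3-b]pyran-5-one, via 1-oxatriene 5-methoxy-3-(3-methylbut-2-en-1-ylidene)-6-(3-methylbut-2-en-1-yl)pyran-2,4-dione 7 (not isolated)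
Conditions: ethylenediammonium diacetate (20 mol %), CH2Cl2, 40 °C
Reagents that add atoms: none
Why: Amine-salt-catalysed Knoevenagel condensation at the nucleophilic C3 of 5 gives the 1-oxatriene 7, which closes by oxa-6π electrocyclisation onto the C4 oxygen (formal [3+3] annulation). Closure on this oxygen keeps the 2-pyranone lactone, the established outcome for 4-hydroxy-2-pyranones with β,β-disubstituted enals.

Step 4
Reactants: 9 2-bromo-4-methoxybenzaldehyde; 10 diethyl {2-[methoxy(methyl)amino]-2-oxoethyl}phosphonate
Product: 11 (2E)-3-(2-bromo-4-methoxyphenyl)-N-methoxy-N-methylprop-2-enamide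
Conditions: NaH, THF, 0 °C to rt
Reagents that add atoms: none
Why: Horner–Wadsworth–Emmons olefination with a stabilised phosphonate anion; it brings in two carbons and the Weinreb amide in one step, and alkene geometry does not matter because the double bond is reduced next.

Step 5
Reactants: 11 (2E)-3-(2-bromo-4-methoxyphenyl)-N-methoxy-N-methylprop-2-enamide
Product: 12 3-(2-bromo-4-methoxyphenyl)-N-methoxy-N-methylpropanamide
Conditions: TsNHNH2 (excess), NaOAc, DME/H2O, reflux
Reagents that add atoms: none
Why: Diimide, formed by base-induced fragmentation of the sulfonyl hydrazide, transfers H2 in a concerted syn fashion to the conjugated C=C only. The aryl C–Br bond, the amide N–O bond and the aryl ether, all at risk under catalytic hydrogenation, are inert.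

Step 6
Reactants: 12 3-(2-bromo-4-methoxyphenyl)-N-methoxy-N-methylpropanamide; 13 ethynylmagnesium bromide
Product: 14 5-(2-bromo-4-methoxyphenyl)pent-1-yn-3-one
Conditions: HC≡CMgBr (2.5 equiv), THF, 0 °C to rt; inverse quench into cold 1 M HCl
Reagents that add atoms: none
Why: Weinreb ketone synthesis: the magnesium-chelated tetrahedral intermediate holds until work-up, so no tertiary alcohol forms. Pouring into cold acid protonates the released N,O-dimethylhydroxylamine before it can add to the ynone.

Step 7
Reactants: 8 8-methoxy-2,2-dimethyl-7-(3-methylbut-2-en-1-yl)-2H,5H-pyrano[4,3-b]pyran-5-one; 14 5-(2-bromo-4-methoxyphenyl)pent-1-yn-3-one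
Product: 16 3-(2-bromo-4-methoxyphenyl)-1-[8-methoxy-2,2-dimethyl-7-(3-methylbut-2-en-1-yl)-2H-chromen-6-yl]propan-1-one, via bridged lactone cycloadduct 15 (not isolated)
Conditions: 14 (1.5 equiv, in portions), BHT (5 mol %), degassed toluene, sealed tube, 140 °C
Reagents that add atoms: none
Why: Thermal normal-demand [4+2] cycloaddition of the 2-pyranone diene of 8 (C4a=C8a–C8=C7) with the ynone as dienophile gives the bridged lactone 15, which expels CO2 by [4+2] cycloreversion and so aromatises. The closest known reaction type is the Diels–Alder/decarboxylation of 4-alkoxy-2-pyranones with acetylenic ketones and esters to give benzenes; this ring-fused, fully substituted diene is a new member of that class. Ring B is closed as a six-membered carbocycle by the intermolecular cycloaddition itself, the new bonds being C1'–C2' (ynone C2 to pyranone C7) and C5'–C6' (ynone C1 to pyranone C4a), so no ring-closure descriptor of a chain cyclisation applies. No stereocentre is created, since the two bridgeheads of 15 end as aromatic carbons. The step needs regioselectivity: C4a is the nucleophilic diene terminus, being the α-carbon of the vinylogous carbonate O1–C8a=C4a–C5=O and also reached by the ring oxygen O6 through C7=C8, and in an asynchronous transition state it should bond first to the electrophilic terminal carbon of the ynone, which puts the acyl group next to the prenyl-bearing carbon. The C8 methoxy group donates towards C7 and is the one opposing influence, set against two matched oxygen donors. The step also needs periselectivity over the 2H-pyran diene (C3=C4–C4a=C8a) and the prenyl group: only the pyranone adduct is removed irreversibly by CO2 loss, an adduct across the 2H-pyran diene would give up the pyranone conjugation and can revert, and a thermal ene reaction of the prenyl group with an ynone normally needs Lewis acid. BHT and a degassed sealed tube are there to keep the terminal ynone from radical oligomerisation.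

Step 8
Reactants: 16 3-(2-bromo-4-methoxyphenyl)-1-[8-methoxy-2,2-dimethyl-7-(3-methylbut-2-en-1-yl)-2H-chromen-6-yl]propan-1-one
Product: 17 (1S)-3-(2-bromo-4-methoxyphenyl)-1-[8-methoxy-2,2-dimethyl-7-(3-methylbut-2-en-1-yl)-2H-chromen-6-yl]propan-1-ol
Conditions: RuCl[(S,S)-TsDPEN](p-cymene) (2 mol %), HCO2H/Et3N (5:2), EtOAc, 40 °C
Reagents that add atoms: none
Why: Noyori–Ikariya asymmetric transfer hydrogenation: the ruthenium hydride formed from formate passes hydride and proton to the ketone through a six-membered outer-sphere transition state in which a CH/π contact between p-cymene and the ketone aryl fixes the face. With the (S,S)-ligand aryl alkyl ketones give the (S)-alcohol, here the future (2S) centre. The alkenes and the aryl bromide are not touched by this polar hydride transfer.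

Step 9
Reactants: 17 (1S)-3-(2-bromo-4-methoxyphenyl)-1-[8-methoxy-2,2-dimethyl-7-(3-methylbut-2-en-1-yl)-2H-chromen-6-yl]propan-1-ol
Product: 18 (2S)-7-methoxy-2-[8-methoxy-2,2-dimethyl-7-(3-methylbut-2-en-1-yl)-2H-chromen-6-yl]-3,4-dihydro-2H-chromene
Conditions: CuI (10 mol %), 3,4,7,8-tetramethyl-1,10-phenanthroline (20 mol %), Cs2CO3, toluene, 110 °C
Reagents that add atoms: none
Why: Intramolecular Ullmann-type C–O coupling: the caesium alkoxide binds monovalent copper, the C–Br bond adds oxidatively and reductive elimination closes the six-membered ring C. The carbinol C–O bond is never broken, so the (S) configuration is carried over as (2S).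

Step 10
Reactants: 18 (2S)-7-methoxy-2-[8-methoxy-2,2-dimethyl-7-(3-methylbut-2-en-1-yl)-2H-chromen-6-yl]-3,4-dihydro-2H-chromene
Product: 19 kazinol B, (2S)-2-[8-hydroxy-2,2-dimethyl-7-(3-methylbut-2-en-1-yl)-2H-chromen-6-yl]-3,4-dihydro-2H-chromen-7-ol
Conditions: NaSEt (10 equiv), DMF, 130 °C; aq NH4Cl
Reagents that add atoms: none
Why: Thiolate SN2 dealkylation of aryl methyl ethers: the C8 methoxy group, twisted out of conjugation by two ortho substituents, should go first and the ordinary ring A anisole second, on a separate ring that the first phenoxide does not deactivate. The medium is basic and non-oxidising, so prenyl, chromene and the C2 centre should survive.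

## Compound list

1 | 4-methylpent-3-enoic acid | CC(C)=CCC(=O)O | starting material
2 | methyl 4-methoxy-3-oxobutanoate | COCC(=O)CC(=O)OC | starting material
3 | 1-(1H-imidazol-1-yl)-4-methylpent-3-en-1-one | CC(C)=CCC(=O)n1ccnc1 | intermediate (not isolated)
4 | methyl 4-methoxy-8-methyl-3,5-dioxonon-7-enoate (racemic) | COC(=O)CC(=O)C(OC)C(=O)CC=C(C)C | intermediate
5 | 4-hydroxy-5-methoxy-6-(3-methylbut-2-en-1-yl)-2H-pyran-2-one | COC1=C(CC=C(C)C)OC(=O)C=C1O | intermediate
6 | 3-methylbut-2-enal | CC(C)=CC=O | starting material
7 | 5-methoxy-3-(3-methylbut-2-en-1-ylidene)-6-(3-methylbut-2-en-1-yl)-2H-pyran-2,4(3H)-dione (alkylidene geometry not defined) | O=C1OC(CC=C(C)C)=C(OC)C(=O)C1=CC=C(C)C | intermediate (not isolated)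
8 | 8-methoxy-2,2-dimethyl-7-(3-methylbut-2-en-1-yl)-2H,5H-pyrano[4,3-b]pyran-5-one | O=C1OC(CC=C(C)C)=C(OC)C2=C1C=CC(C)(C)O2 | intermediate
9 | 2-bromo-4-methoxybenzaldehyde | COc1ccc(C=O)c(Br)c1 | starting material
10 | diethyl {2-[methoxy(methyl)amino]-2-oxoethyl}phosphonate | CCOP(=O)(OCC)CC(=O)N(C)OC | starting material
11 | (2E)-3-(2-bromo-4-methoxyphenyl)-N-methoxy-N-methylprop-2-enamide | CON(C)C(=O)/C=C/c1ccc(OC)cc1Br | intermediate
12 | 3-(2-bromo-4-methoxyphenyl)-N-methoxy-N-methylpropanamide | CON(C)C(=O)CCc1ccc(OC)cc1Br | intermediate
13 | ethynylmagnesium bromide | C#C[Mg]Br | starting material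
14 | 5-(2-bromo-4-methoxyphenyl)pent-1-yn-3-one | C#CC(=O)CCc1ccc(OC)cc1Br | intermediate
15 | bridged lactone cycloadduct of 8 and 14 (2-oxabicyclo[2.2.2]octa-5,7-dien-3-one core, lactone bridge between former pyranone C7 and C4a; racemic) | CC(C)=CCC12OC(=O)C3(C=C2C(=O)CCc2ccc(OC)cc2Br)C=CC(C)(C)OC3=C1OC | intermediate (not isolated)
16 | 3-(2-bromo-4-methoxyphenyl)-1-[8-methoxy-2,2-dimethyl-7-(3-methylbut-2-en-1-yl)-2H-chromen-6-yl]propan-1-one | CC(C)=CCc1c(C(=O)CCc3ccc(OC)cc3Br)cc2c(c1OC)OC(C)(C)C=C2 | intermediate
17 | (1S)-3-(2-bromo-4-methoxyphenyl)-1-[8-methoxy-2,2-dimethyl-7-(3-methylbut-2-en-1-yl)-2H-chromen-6-yl]propan-1-ol | CC(C)=CCc1c([C@@H](O)CCc3ccc(OC)cc3Br)cc2c(c1OC)OC(C)(C)C=C2 | intermediate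
18 | (2S)-7-methoxy-2-[8-methoxy-2,2-dimethyl-7-(3-methylbut-2-en-1-yl)-2H-chromen-6-yl]-3,4-dihydro-2H-chromene | CC(C)=CCc1c([C@@H]2CCc3ccc(OC)cc3O2)cc2c(c1OC)OC(C)(C)C=C2 | intermediate
19 | kazinol B, (2S)-2-[8-hydroxy-2,2-dimethyl-7-(3-methylbut-2-en-1-yl)-2H-chromen-6-yl]-3,4-dihydro-2H-chromen-7-ol | CC(C)=CCc1c([C@@H]2CCc3ccc(O)cc3O2)cc2c(c1O)OC(C)(C)C=C2 | target

## Step count and weak points

Total steps: 10. Longest linear sequence: 7 (steps 1–3 or 4–6, then 7–10).

**Step 7 (key step).**
- What may go wrong: the terminal ynone may be consumed by oligomerisation before the crowded, fully substituted pyranone diene engages. Regiocontrol may also erode, because the C8 methoxy group pushes electron density towards C7 against the C8a oxygen.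
- Fallback (sets out from 8, returns at 16): the side chain is attached after the benzannulation. Compound 8 is heated with a large excess of the cheap, volatile but-3-yn-2-one in a sealed tube and should pass through the bridged lactone cycloadduct F1 to the methyl ketone 1-[8-methoxy-2,2-dimethyl-7-(3-methylbut-2-en-1-yl)-2H-chromen-6-yl]ethan-1-one F2. Claisen–Schmidt condensation of F2 with aldehyde 9 (KOH, EtOH) should give the enone (2E)-3-(2-bromo-4-methoxyphenyl)-1-[8-methoxy-2,2-dimethyl-7-(3-methylbut-2-en-1-yl)-2H-chromen-6-yl]prop-2-en-1-one F3. Conjugate reduction of F3 with [CuH(PPh3)]6, which spares isolated alkenes and the aryl bromide, returns 16.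
- Limit of the fallback: it removes the fragile elaborated ynone from the thermal step and lets regiochemistry be assigned on F2 before the second fragment is invested. It does not change the intrinsic regiochemical preference of the diene.

**Step 1.**
- What may go wrong: proton transfer from the α-CH2 of the β,γ-unsaturated acyl imidazole to the strongly basic dianion, which quenches both partners, and migration of the double bond into conjugation.
- Fallback (sets out from 2, returns at 8): the prenyl group is introduced after the bicycle is built.
  - The dianion of 2 is acylated with 1-acetylimidazole to give methyl 4-methoxy-3,5-dioxohexanoate F4.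
  - DBU lactonisation gives 4-hydroxy-5-methoxy-6-methyl-2H-pyran-2-one F5.
  - Condensation with 6 under the conditions of step 3 passes through the oxatriene 5-methoxy-6-methyl-3-(3-methylbut-2-en-1-ylidene)-2H-pyran-2,4(3H)-dione F6 to 8-methoxy-2,2,7-trimethyl-2H,5H-pyrano[4,3-b]pyran-5-one F7.
  - F7 is deprotonated at the 7-methyl group with LiN(i-Pr)2 (THF, −78 °C), transmetalated with ZnCl2 and coupled with 1-bromo-2-methylprop-1-ene under Pd(PPh3)4 (Negishi coupling) to give 8.

**Step 8.**
- What may go wrong: slow turnover and poor facial selectivity, because the ketone is electron-rich and flanked by the ortho prenyl group, which disturbs the arene/aryl contact that fixes the face.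
- Fallback (sets out from 16, returns at 17): the catalytic outer-sphere reduction is replaced by a stoichiometric, sterically driven chiral borane, (−)-B-chlorodiisopinocampheylborane in THF at −25 °C with diethanolamine work-up. This reagent is at its best with hindered aryl alkyl ketones, gives the (S)-alcohol from such ketones and has no B–H bond to add to the alkenes. No new compound is made.

**Step 10.**
- What may go wrong: stalling at the mono-phenoxide, because the second demethylation must occur on an already anionic molecule, and slow thiolate attack at the benzylic C2–O bond under the forcing conditions then needed.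
- Fallback (sets out from 8, returns at 19): ring A is carried as a methoxymethyl ether, so the thiolate is asked only for the activated C8 methyl ether.
  - 2-Bromo-4-hydroxybenzaldehyde F8 is protected (MOMCl, i-Pr2NEt) as 2-bromo-4-(methoxymethoxy)benzaldehyde F9.
  - The operations of steps 4–6 (cold aqueous NaHSO4 quench in the last) take F9 through (2E)-3-[2-bromo-4-(methoxymethoxy)phenyl]-N-methoxy-N-methylprop-2-enamide F10 and 3-[2-bromo-4-(methoxymethoxy)phenyl]-N-methoxy-N-methylpropanamide F11 to 5-[2-bromo-4-(methoxymethoxy)phenyl]pent-1-yn-3-one F12.
  - Cycloaddition of F12 with 8 passes through the bridged lactone cycloadduct F13 to the ketone 3-[2-bromo-4-(methoxymethoxy)phenyl]-1-[8-methoxy-2,2-dimethyl-7-(3-methylbut-2-en-1-yl)-2H-chromen-6-yl]propan-1-one F14.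
  - Transfer hydrogenation as in step 8 gives the (1S)-alcohol F15, and copper-catalysed closure as in step 9 gives the flavan (2S)-7-(methoxymethoxy)-2-[8-methoxy-2,2-dimethyl-7-(3-methylbut-2-en-1-yl)-2H-chromen-6-yl]-3,4-dihydro-2H-chromene F16.
  - The MOM group is removed with catalytic HCl in methanol at ambient temperature to give 3'-O-methylkazinol B F17. The C3' oxygen is still methylated at this point, so no ortho-prenylphenol meets acid.
  - One thiolate demethylation of F17 (NaSEt, DMF, about 110 °C) returns 19.

## Further compounds

F1 | step 7 | bridged lactone cycloadduct of 8 and but-3-yn-2-one (racemic, not isolated) | CC(C)=CCC12OC(=O)C3(C=C2C(C)=O)C=CC(C)(C)OC3=C1OC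
F2 | step 7 | 1-[8-methoxy-2,2-dimethyl-7-(3-methylbut-2-en-1-yl)-2H-chromen-6-yl]ethan-1-one | CC(C)=CCc1c(C(C)=O)cc2c(c1OC)OC(C)(C)C=C2
F3 | step 7 | (2E)-3-(2-bromo-4-methoxyphenyl)-1-[8-methoxy-2,2-dimethyl-7-(3-methylbut-2-en-1-yl)-2H-chromen-6-yl]prop-2-en-1-one | CC(C)=CCc1c(C(=O)/C=C/c3ccc(OC)cc3Br)cc2c(c1OC)OC(C)(C)C=C2
F4 | step 1 | methyl 4-methoxy-3,5-dioxohexanoate (racemic) | COC(=O)CC(=O)C(OC)C(C)=O
F5 | step 1 | 4-hydroxy-5-methoxy-6-methyl-2H-pyran-2-one | COC1=C(C)OC(=O)C=C1O
F6 | step 1 | 5-methoxy-6-methyl-3-(3-methylbut-2-en-1-ylidene)-2H-pyran-2,4(3H)-dione (not isolated) | O=C1OC(C)=C(OC)C(=O)C1=CC=C(C)C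
F7 | step 1 | 8-methoxy-2,2,7-trimethyl-2H,5H-pyrano[4,3-b]pyran-5-one | O=C1OC(C)=C(OC)C2=C1C=CC(C)(C)O2
F0 | step 8 | none | none
F8 | step 10 | 2-bromo-4-hydroxybenzaldehyde | O=Cc1ccc(O)cc1Br
F9 | step 10 | 2-bromo-4-(methoxymethoxy)benzaldehyde | COCOc1ccc(C=O)c(Br)c1
F10 | step 10 | (2E)-3-[2-bromo-4-(methoxymethoxy)phenyl]-N-methoxy-N-methylprop-2-enamide | CON(C)C(=O)/C=C/c1ccc(OCOC)cc1Br
F11 | step 10 | 3-[2-bromo-4-(methoxymethoxy)phenyl]-N-methoxy-N-methylpropanamide | CON(C)C(=O)CCc1ccc(OCOC)cc1Br
F12 | step 10 | 5-[2-bromo-4-(methoxymethoxy)phenyl]pent-1-yn-3-one | C#CC(=O)CCc1ccc(OCOC)cc1Br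
F13 | step 10 | bridged lactone cycloadduct of 8 and F12 (racemic, not isolated) | CC(C)=CCC12OC(=O)C3(C=C2C(=O)CCc2ccc(OCOC)cc2Br)C=CC(C)(C)OC3=C1OC
F14 | step 10 | 3-[2-bromo-4-(methoxymethoxy)phenyl]-1-[8-methoxy-2,2-dimethyl-7-(3-methylbut-2-en-1-yl)-2H-chromen-6-yl]propan-1-one | CC(C)=CCc1c(C(=O)CCc3ccc(OCOC)cc3Br)cc2c(c1OC)OC(C)(C)C=C2
F15 | step 10 | (1S)-3-[2-bromo-4-(methoxymethoxy)phenyl]-1-[8-methoxy-2,2-dimethyl-7-(3-methylbut-2-en-1-yl)-2H-chromen-6-yl]propan-1-ol | CC(C)=CCc1c([C@@H](O)CCc3ccc(OCOC)cc3Br)cc2c(c1OC)OC(C)(C)C=C2
F16 | step 10 | (2S)-7-(methoxymethoxy)-2-[8-methoxy-2,2-dimethyl-7-(3-methylbut-2-en-1-yl)-2H-chromen-6-yl]-3,4-dihydro-2H-chromene | CC(C)=CCc1c([C@@H]2CCc3ccc(OCOC)cc3O2)cc2c(c1OC)OC(C)(C)C=C2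
F17 | step 10 | 3'-O-methylkazinol B, (2S)-2-[8-methoxy-2,2-dimethyl-7-(3-methylbut-2-en-1-yl)-2H-chromen-6-yl]-3,4-dihydro-2H-chromen-7-ol | CC(C)=CCc1c([C@@H]2CCc3ccc(O)cc3O2)cc2c(c1OC)OC(C)(C)C=C2
A1 | alternative 1 | (2S)-2-[8-(tert-butyldimethylsilyloxy)-2,2-dimethyl-2H-chromen-6-yl]chroman-7-yl pivalate | CC1(C)C=Cc2cc(cc(O[Si](C)(C)C(C)(C)C)c2O1)[C@@H]1CCc2ccc(OC(=O)C(C)(C)C)cc2O1
A2 | alternative 1 | 2-hydroxy-4-(pivaloyloxy)benzyl alcohol | CC(C)(C)C(=O)Oc1ccc(CO)c(O)c1
A3 | alternative 1 | 8-(tert-butyldimethylsilyloxy)-2,2-dimethyl-6-vinyl-2H-chromene | C=Cc1cc(O[Si](C)(C)C(C)(C)C)c2OC(C)(C)C=Cc2c1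
A4 | alternative 2 | (2S)-2-[8-(tert-butyldimethylsilyloxy)-2,2-dimethyl-7-(3-methylbut-2-en-1-yl)-2H-chromen-6-yl]-2,3,4,4a,5,6-hexahydro-7H-chromen-7-one (both C4a epimers) | CC(C)=CCc1c(cc2C=CC(C)(C)Oc2c1O[Si](C)(C)C(C)(C)C)[C@@H]1CCC2CCC(=O)C=C2O1
A5 | alternative 2 | 4-{(3S)-3-[8-(tert-butyldimethylsilyloxy)-2,2-dimethyl-7-(3-methylbut-2-en-1-yl)-2H-chromen-6-yl]-3-hydroxypropyl}cyclohexane-1,3-dione | CC(C)=CCc1c(cc2C=CC(C)(C)Oc2c1O[Si](C)(C)C(C)(C)C)[C@@H](O)CCC1CCC(=O)CC1=O
A6 | alternative 3 | kazinol B 7-O-pivalate | CC(C)=CCc1c(O)c2OC(C)(C)C=Cc2cc1[C@@H]1CCc2ccc(OC(=O)C(C)(C)C)cc2O1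
A7 | alternative 3 | (2S)-2-[3-(2-methylbut-3-en-2-yloxy)-4-(2-methylbut-3-yn-2-yloxy)phenyl]chroman-7-yl pivalate | C=CC(C)(C)Oc1cc(ccc1OC(C)(C)C#C)[C@@H]1CCc2ccc(OC(=O)C(C)(C)C)cc2O1
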